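**Retrosynthetic overview**
1. Colletotryptin C ⇒ acetonide hydrolysis, O-acetylation, desilylation and Boc removal lead back to a fully protected 1,1-bis(indolyl)propane-2,3-diol.
2. The C2–O bond ⇒ D-proline-catalysed α-aminoxylation of a 3,3-bis(indolyl)propanal, followed by reduction.
3. Key C–C bond (C1 to indole C3) ⇒ intermolecular enantioselective Michael (Friedel–Crafts-type conjugate) addition of indole to an (E)-3-(indol-2-yl)acrolein under imidazolidinone iminium catalysis.
4. Enal ⇒ Wittig two-carbon homologation of a 2-formylindole, made by C2 lithiation and formylation of N-Boc-O-TBS-tryptophol.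
5. Rings: both indole ring systems are bought intact (tryptophol, indole). The only ring formed is the temporary dioxolane (step 8), which is opened again in step 12.

Assumption: CIP analysis of the given SMILES gives 1S (bis-indolyl methine) and 2S (carbinol). The facial preferences of the two organocatalysts are taken from their established behaviour with cinnamaldehyde-type enals and simple aldehydes.

**Step 1**
Reactants: 1 tryptophol, 2-(1H-indol-3-yl)ethanol
Product: 2 3-[2-(tert-butyldimethylsilyloxy)ethyl]-1H-indole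
Conditions: TBSCl, imidazole, CH2Cl2, 0 °C to rt
Reagents that add atoms: tert-butyldimethylsilyl chloride (TBSCl), CC(C)(C)[Si](C)(C)Cl
Why: Imidazole-promoted O-silylation masks the primary alcohol against the later organolithium, ylide, hydride and methoxide steps, and the indole N–H is not silylated under these conditions.

**Step 2**
Reactants: 2 3-[2-(tert-butyldimethylsilyloxy)ethyl]-1H-indole
Product: 3 tert-butyl 3-[2-(tert-butyldimethylsilyloxy)ethyl]indole-1-carboxylate
Conditions: Boc2O, DMAP (10 mol %), MeCN, rt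
Reagents that add atoms: di-tert-butyl dicarbonate (Boc2O), CC(C)(C)OC(=O)OC(=O)OC(C)(C)C
Why: DMAP-catalysed N-acylation (carbamate formation) installs a group that directs C2 lithiation, switches off nitrogen donation into the later enal, and blocks closure of N1 onto the later aldehyde.

**Step 3**
Reactants: 3 tert-butyl 3-[2-(tert-butyldimethylsilyloxy)ethyl]indole-1-carboxylate
Product: 6 tert-butyl 3-[2-(tert-butyldimethylsilyloxy)ethyl]-2-formylindole-1-carboxylate, via 2-lithioindole 4 (not isolated), via lithium hemiaminal alkoxide 5 (not isolated)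
Conditions: LiN(i-Pr)2 (commercial solution, 1.3 equiv), THF, −78 °C, 1 h; DMF, −78 to −40 °C; sat. aq. NH4Cl
Reagents that add atoms: N,N-dimethylformamide (DMF), CN(C)C=O
Why: Carbamate-directed C2 lithiation followed by formylation with DMF works because C3 is blocked, the silyl ether is inert, and the hemiaminal alkoxide collapses to the aldehyde only on quench, so no over-addition occurs.

**Step 4**
Reactants: 6 tert-butyl 3-[2-(tert-butyldimethylsilyloxy)ethyl]-2-formylindole-1-carboxylate
Product: 7 tert-butyl 3-[2-(tert-butyldimethylsilyloxy)ethyl]-2-[(E)-3-oxoprop-1-enyl]indole-1-carboxylate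
Conditions: Ph3P=CHCHO (1.2 equiv), toluene, 80 °C
Reagents that add atoms: (triphenylphosphoranylidene)acetaldehyde, O=CC=P(c1ccccc1)(c1ccccc1)c1ccccc1
Why: Wittig olefination with a stabilised ylide gives the E-enal selectively in one step and avoids hydride reagents that could attack the activated indole carbamate.

**Step 5**
Reactants: 7 tert-butyl 3-[2-(tert-butyldimethylsilyloxy)ethyl]-2-[(E)-3-oxoprop-1-enyl]indole-1-carboxylate; 8 indole (1.5 equiv)
Product: 9 tert-butyl 3-[2-(tert-butyldimethylsilyloxy)ethyl]-2-[(1S)-1-(1H-indol-3-yl)-3-oxopropyl]indole-1-carboxylate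
Conditions: (2R,5R)-5-benzyl-2-tert-butyl-3-methylimidazolidin-4-one·CF3CO2H (20 mol %), CH2Cl2/i-PrOH 85:15, −40 °C, 48–72 h
Reagents that add atoms: none
Why: In this enantioselective organocatalytic Michael addition (Friedel–Crafts-type conjugate addition, iminium catalysis with the second-generation MacMillan imidazolidinone), the benzyl and tert-butyl groups shield one face of the E-configured activated enal, so indole C3 attacks the open face of the β-carbon; because the (2S,5S) catalyst gives the opposite spatial sense with crotonaldehyde and cinnamaldehyde, the (2R,5R) catalyst sets the required 1S centre.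

**Step 6**
Reactants: 9 tert-butyl 3-[2-(tert-butyldimethylsilyloxy)ethyl]-2-[(1S)-1-(1H-indol-3-yl)-3-oxopropyl]indole-1-carboxylate
Product: 11 tert-butyl 3-[2-(tert-butyldimethylsilyloxy)ethyl]-2-[(1S,2S)-3-hydroxy-1-(1H-indol-3-yl)-2-(phenylaminooxy)propyl]indole-1-carboxylate, via alpha-aminoxy aldehyde 10 (not isolated)
Conditions: D-proline (25 mol %), PhNO (1.0 equiv), MeCN, −20 °C, 24 h; then MeOH, NaBH4, 0 °C, 15 min
Reagents that add atoms: nitrosobenzene, O=Nc1ccccc1
Why: In the proline-catalysed α-aminoxylation (O-selective nitroso aldol reaction, enamine catalysis) L-proline gives 2R products from simple aldehydes, so D-proline sets 2S under catalyst control; both indoles are blocked at C3 and do not compete for PhNO, immediate borohydride reduction prevents α-epimerisation, and material from the minor enantiomer of 9 becomes a separable diastereomer.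

**Step 7**
Reactants: 11 tert-butyl 3-[2-(tert-butyldimethylsilyloxy)ethyl]-2-[(1S,2S)-3-hydroxy-1-(1H-indol-3-yl)-2-(phenylaminooxy)propyl]indole-1-carboxylate
Product: 12 tert-butyl 3-[2-(tert-butyldimethylsilyloxy)ethyl]-2-[(1S,2S)-2,3-dihydroxy-1-(1H-indol-3-yl)propyl]indole-1-carboxylate
Conditions: H2 (1 atm), Pd/C (10 wt % Pd on carbon), MeOH, rt
Reagents that add atoms: none
Why: Hydrogenolysis of the weak N–O bond under neutral conditions frees the secondary alcohol without touching the C–O stereocentre, the indoles, the Boc group or the silyl ether, and the absence of base avoids Boc migration from nitrogen to oxygen.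

**Step 8**
Reactants: 12 tert-butyl 3-[2-(tert-butyldimethylsilyloxy)ethyl]-2-[(1S,2S)-2,3-dihydroxy-1-(1H-indol-3-yl)propyl]indole-1-carboxylate
Product: 13 tert-butyl 3-[2-(tert-butyldimethylsilyloxy)ethyl]-2-[(S)-[(4S)-2,2-dimethyl-1,3-dioxolan-4-yl](1H-indol-3-yl)methyl]indole-1-carboxylate
Conditions: Me2C(OMe)2, PPTS (10 mol %), CH2Cl2, rt
Reagents that add atoms: 2,2-dimethoxypropane, COC(C)(C)OC
Why: Acid-catalysed transketalisation closes the five-membered acetonide on the terminal 1,2-diol, so that only the side-chain oxygen can be acetylated later, and neither stereocentre is involved in bond breaking.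

**Step 9**
Reactants: 13 tert-butyl 3-[2-(tert-butyldimethylsilyloxy)ethyl]-2-[(S)-[(4S)-2,2-dimethyl-1,3-dioxolan-4-yl](1H-indol-3-yl)methyl]indole-1-carboxylate
Product: 14 3-[2-(tert-butyldimethylsilyloxy)ethyl]-2-[(S)-[(4S)-2,2-dimethyl-1,3-dioxolan-4-yl](1H-indol-3-yl)methyl]-1H-indole
Conditions: NaOMe (0.3 equiv), MeOH/THF, rt to 40 °C
Reagents that add atoms: none
Why: Methoxide-catalysed methanolysis cleaves the acyl-azole-like, sterically strained indole carbamate under conditions that leave the acetonide, the primary silyl ether and the non-acidic bis-indolyl methine untouched; it is done before any acetate is present.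

**Step 10**
Reactants: 14 3-[2-(tert-butyldimethylsilyloxy)ethyl]-2-[(S)-[(4S)-2,2-dimethyl-1,3-dioxolan-4-yl](1H-indol-3-yl)methyl]-1H-indole
Product: 15 2-{2-[(S)-[(4S)-2,2-dimethyl-1,3-dioxolan-4-yl](1H-indol-3-yl)methyl]-1H-indol-3-yl}ethanol
Conditions: Bu4NF (1.2 equiv), THF, 0 °C to rt
Reagents that add atoms: none
Why: Fluoride-mediated desilylation is driven by the strong Si–F bond and is orthogonal to the acetonide and the free indoles.

**Step 11**
Reactants: 15 2-{2-[(S)-[(4S)-2,2-dimethyl-1,3-dioxolan-4-yl](1H-indol-3-yl)methyl]-1H-indol-3-yl}ethanol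
Product: 16 2-{2-[(S)-[(4S)-2,2-dimethyl-1,3-dioxolan-4-yl](1H-indol-3-yl)methyl]-1H-indol-3-yl}ethyl acetate
Conditions: Ac2O (1.2 equiv), pyridine, 0 °C to rt
Reagents that add atoms: acetic anhydride, CC(=O)OC(C)=O
Why: O-acetylation of the only free hydroxyl is chemoselective because indole N–H groups are not acylated by Ac2O/pyridine without deprotonation or DMAP.

**Step 12**
Reactants: 16 2-{2-[(S)-[(4S)-2,2-dimethyl-1,3-dioxolan-4-yl](1H-indol-3-yl)methyl]-1H-indol-3-yl}ethyl acetate
Product: 17 colletotryptin C, 2-{2-[(1S,2S)-2,3-dihydroxy-1-(1H-indol-3-yl)propyl]-1H-indol-3-yl}ethyl acetate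
Conditions: AcOH/H2O 4:1, 40 °C
Reagents that add atoms: none
Why: Mild acid-catalysed acetal hydrolysis removes the terminal acetonide with retention of both C–O bonds, while aqueous acetic acid is too weak to cleave the acetate or to trigger retro-Friedel–Crafts scrambling of the bis-indolyl methine.

**Compound list**
1 | tryptophol, 2-(1H-indol-3-yl)ethanol | OCCc1c[nH]c2ccccc12 | starting material
2 | 3-[2-(tert-butyldimethylsilyloxy)ethyl]-1H-indole | CC(C)(C)[Si](C)(C)OCCc1c[nH]c2ccccc12 | intermediate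
3 | tert-butyl 3-[2-(tert-butyldimethylsilyloxy)ethyl]indole-1-carboxylate | CC(C)(C)[Si](C)(C)OCCc1cn(C(=O)OC(C)(C)C)c2ccccc12 | intermediate
4 | 2-lithio derivative of 3 (formed in the flask) | CC(C)(C)[Si](C)(C)OCCc1c([Li])n(C(=O)OC(C)(C)C)c2ccccc12 | intermediate
5 | lithium hemiaminal alkoxide from 4 and DMF (formed in the flask) | CC(C)(C)[Si](C)(C)OCCc1c(C(O[Li])N(C)C)n(C(=O)OC(C)(C)C)c2ccccc12 | intermediate
6 | tert-butyl 3-[2-(tert-butyldimethylsilyloxy)ethyl]-2-formylindole-1-carboxylate | CC(C)(C)[Si](C)(C)OCCc1c(C=O)n(C(=O)OC(C)(C)C)c2ccccc12 | intermediate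
7 | tert-butyl 3-[2-(tert-butyldimethylsilyloxy)ethyl]-2-[(E)-3-oxoprop-1-enyl]indole-1-carboxylate | CC(C)(C)[Si](C)(C)OCCc1c(/C=C/C=O)n(C(=O)OC(C)(C)C)c2ccccc12 | intermediate
8 | indole | c1ccc2[nH]ccc2c1 | starting material
9 | tert-butyl 3-[2-(tert-butyldimethylsilyloxy)ethyl]-2-[(1S)-1-(1H-indol-3-yl)-3-oxopropyl]indole-1-carboxylate | CC(C)(C)[Si](C)(C)OCCc1c([C@H](c2c[nH]c3ccccc23)CC=O)n(C(=O)OC(C)(C)C)c2ccccc12 | intermediate
10 | tert-butyl 3-[2-(tert-butyldimethylsilyloxy)ethyl]-2-[(1S,2S)-1-(1H-indol-3-yl)-3-oxo-2-(phenylaminooxy)propyl]indole-1-carboxylate (formed in the flask) | CC(C)(C)[Si](C)(C)OCCc1c([C@H](c2c[nH]c3ccccc23)[C@H](ONc2ccccc2)C=O)n(C(=O)OC(C)(C)C)c2ccccc12 | intermediate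
11 | tert-butyl 3-[2-(tert-butyldimethylsilyloxy)ethyl]-2-[(1S,2S)-3-hydroxy-1-(1H-indol-3-yl)-2-(phenylaminooxy)propyl]indole-1-carboxylate | CC(C)(C)[Si](C)(C)OCCc1c([C@H](c2c[nH]c3ccccc23)[C@H](ONc2ccccc2)CO)n(C(=O)OC(C)(C)C)c2ccccc12 | intermediate
12 | tert-butyl 3-[2-(tert-butyldimethylsilyloxy)ethyl]-2-[(1S,2S)-2,3-dihydroxy-1-(1H-indol-3-yl)propyl]indole-1-carboxylate | CC(C)(C)[Si](C)(C)OCCc1c([C@H](c2c[nH]c3ccccc23)[C@H](O)CO)n(C(=O)OC(C)(C)C)c2ccccc12 | intermediate
13 | tert-butyl 3-[2-(tert-butyldimethylsilyloxy)ethyl]-2-[(S)-[(4S)-2,2-dimethyl-1,3-dioxolan-4-yl](1H-indol-3-yl)methyl]indole-1-carboxylate | CC(C)(C)[Si](C)(C)OCCc1c([C@H](c2c[nH]c3ccccc23)[C@H]2COC(C)(C)O2)n(C(=O)OC(C)(C)C)c2ccccc12 | intermediate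
14 | 3-[2-(tert-butyldimethylsilyloxy)ethyl]-2-[(S)-[(4S)-2,2-dimethyl-1,3-dioxolan-4-yl](1H-indol-3-yl)methyl]-1H-indole | CC(C)(C)[Si](C)(C)OCCc1c([C@H](c2c[nH]c3ccccc23)[C@H]2COC(C)(C)O2)[nH]c2ccccc12 | intermediate
15 | 2-{2-[(S)-[(4S)-2,2-dimethyl-1,3-dioxolan-4-yl](1H-indol-3-yl)methyl]-1H-indol-3-yl}ethanol | OCCc1c([C@H](c2c[nH]c3ccccc23)[C@H]2COC(C)(C)O2)[nH]c2ccccc12 | intermediate
16 | 2-{2-[(S)-[(4S)-2,2-dimethyl-1,3-dioxolan-4-yl](1H-indol-3-yl)methyl]-1H-indol-3-yl}ethyl acetate | CC(=O)OCCc1c([C@H](c2c[nH]c3ccccc23)[C@H]2COC(C)(C)O2)[nH]c2ccccc12 | intermediate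
17 | colletotryptin C, 2-{2-[(1S,2S)-2,3-dihydroxy-1-(1H-indol-3-yl)propyl]-1H-indol-3-yl}ethyl acetate | CC(=O)OCCc1c([C@H](c2c[nH]c3ccccc23)[C@H](O)CO)[nH]c2ccccc12 | target

**Total step count:** 12. **Longest linear sequence:** 12 (from tryptophol 1; indole 8 enters at step 5).

**Steps most likely to fail**

Step 5 (Michael addition). The β-carbon of enal 7 is flanked by the N-Boc group and the C3 side chain, so the addition may be slow or less selective than with cinnamaldehyde.

The fallback sets out from 8 and 2 and comes back at 14.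
- Indole 8 is condensed with commercial (R)-2,2-dimethyl-1,3-dioxolane-4-carbaldehyde (D-mannitol-derived) and p-toluenesulfinic acid (TsOH catalyst, EtOAc, rt). This gives the sulfonyl indole 3-{[(4R)-2,2-dimethyl-1,3-dioxolan-4-yl](4-methylphenylsulfonyl)methyl}-1H-indole F1 as a mixture of epimers at the sulfonyl carbon.
- InBr3 (10 mol %) in CH2Cl2 expels the sulfinate to give the vinylogous imine 3-{[(4S)-2,2-dimethyl-1,3-dioxolan-4-yl]methylidene}-3H-indole F2.
- F2 is trapped in the same flask at its exocyclic carbon by C2 of silyl ether 2 in a conjugate Friedel–Crafts addition, which delivers 14 directly.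
- The carbinol stereocentre is now bought from the chiral pool, and only C1 depends on substrate control. The unwanted C1 epimer 3-[2-(tert-butyldimethylsilyloxy)ethyl]-2-[(R)-[(4S)-2,2-dimethyl-1,3-dioxolan-4-yl](1H-indol-3-yl)methyl]-1H-indole F3 is removed by chromatography.

Step 6 (α-aminoxylation). The β,β-diaryl aldehyde 9 may form its enamine slowly, which lets nitrosobenzene decompose, and the β-stereocentre may be mismatched with the catalyst.

The fallback sets out from 9 and comes back at 12, replacing organocatalysis by auxiliary control.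
- Pinnick oxidation (NaClO2, NaH2PO4, 2-methyl-2-butene, t-BuOH/H2O) gives (3S)-3-{1-(tert-butoxycarbonyl)-3-[2-(tert-butyldimethylsilyloxy)ethyl]indol-2-yl}-3-(1H-indol-3-yl)propanoic acid F4.
- Coupling with (S)-4-benzyloxazolidin-2-one (DCC, DMAP, CH2Cl2) gives the N-acyl oxazolidinone (imide of acid F4 with the 4S auxiliary) F5.
- Enolisation with NaN(SiMe3)2 (2.2 equiv, the first taken up by the indole N–H) in THF at −78 °C is followed by oxidation with 2-(phenylsulfonyl)-3-phenyloxaziridine and an acetic acid quench at −78 °C. The oxidant approaches the chelated Z-enolate opposite to the benzyl group, giving the (2S,3S)-2-hydroxy imide F6.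
- LiBH4 in THF/MeOH at 0 °C then releases diol 12 and the auxiliary.

Step 3 (lithiation and formylation). The amide base may attack the Boc group, or the Boc group may migrate from nitrogen to the lithiated carbon, which lowers the yield of 6.

The fallback sets out from 2 and comes back at 7, replacing carbanion chemistry by halogenation and cross-coupling.
- NBS in CH2Cl2 at 0 °C brominates the 3-substituted indole at C2 to give 2-bromo-3-[2-(tert-butyldimethylsilyloxy)ethyl]-1H-indole F7.
- F7 is protected at once (Boc2O, DMAP, MeCN) to give tert-butyl 2-bromo-3-[2-(tert-butyldimethylsilyloxy)ethyl]indole-1-carboxylate F8.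
- Heck coupling of F8 with acrolein (Pd(OAc)2, Bu4NCl, NaHCO3, DMF, 70 °C) gives E-enal 7 directly.

**Further compounds**
F1 | step 5 | 3-{[(4R)-2,2-dimethyl-1,3-dioxolan-4-yl](4-methylphenylsulfonyl)methyl}-1H-indole (epimers at the sulfonyl carbon) | Cc1ccc(cc1)S(=O)(=O)C(c1c[nH]c2ccccc12)[C@H]1COC(C)(C)O1
F2 | step 5 | 3-{[(4S)-2,2-dimethyl-1,3-dioxolan-4-yl]methylidene}-3H-indole | N1=CC(=C[C@H]2COC(C)(C)O2)c2ccccc12
F3 | step 5 | 3-[2-(tert-butyldimethylsilyloxy)ethyl]-2-[(R)-[(4S)-2,2-dimethyl-1,3-dioxolan-4-yl](1H-indol-3-yl)methyl]-1H-indole | CC(C)(C)[Si](C)(C)OCCc1c([C@@H](c2c[nH]c3ccccc23)[C@H]2COC(C)(C)O2)[nH]c2ccccc12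
F4 | step 6 | (3S)-3-{1-(tert-butoxycarbonyl)-3-[2-(tert-butyldimethylsilyloxy)ethyl]indol-2-yl}-3-(1H-indol-3-yl)propanoic acid | CC(C)(C)[Si](C)(C)OCCc1c([C@H](c2c[nH]c3ccccc23)CC(=O)O)n(C(=O)OC(C)(C)C)c2ccccc12
F5 | step 6 | tert-butyl 2-{(1S)-3-[(4S)-4-benzyl-2-oxooxazolidin-3-yl]-1-(1H-indol-3-yl)-3-oxopropyl}-3-[2-(tert-butyldimethylsilyloxy)ethyl]indole-1-carboxylate | CC(C)(C)[Si](C)(C)OCCc1c([C@H](c2c[nH]c3ccccc23)CC(=O)N2[C@@H](Cc3ccccc3)COC2=O)n(C(=O)OC(C)(C)C)c2ccccc12
F6 | step 6 | tert-butyl 2-{(1S,2S)-3-[(4S)-4-benzyl-2-oxooxazolidin-3-yl]-2-hydroxy-1-(1H-indol-3-yl)-3-oxopropyl}-3-[2-(tert-butyldimethylsilyloxy)ethyl]indole-1-carboxylate | CC(C)(C)[Si](C)(C)OCCc1c([C@H](c2c[nH]c3ccccc23)[C@H](O)C(=O)N2[C@@H](Cc3ccccc3)COC2=O)n(C(=O)OC(C)(C)C)c2ccccc12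
F7 | step 3 | 2-bromo-3-[2-(tert-butyldimethylsilyloxy)ethyl]-1H-indole | CC(C)(C)[Si](C)(C)OCCc1c(Br)[nH]c2ccccc12
F8 | step 3 | tert-butyl 2-bromo-3-[2-(tert-butyldimethylsilyloxy)ethyl]indole-1-carboxylate | CC(C)(C)[Si](C)(C)OCCc1c(Br)n(C(=O)OC(C)(C)C)c2ccccc12
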